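## Retrosynthetic overview

1. Target 28 ⇐ desilylation and O‑tigloylation at C8 of the bicyclic hydroxy lactone 26.
2. Lactone ring of 26 (second ring) ⇐ face‑selective epoxidation of cycloheptene 24 and 5‑exo opening of the oxirane by the side‑chain tert‑butyl ester.
3. Cycloheptene 24 (first ring, key step) ⇐ ring‑closing metathesis of the acyclic diene 23, forming C8=C8a.
4. Diene 23 ⇐ Felkin‑controlled C4–C5 union of fragment A (aldehyde 11: C5–C8 plus the crotonoyl group) with fragment B (iodide 20: C2–C4 and C8a).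
5. Both fragments ⇐ Evans alkylations of (4S)‑4‑benzyloxazolidinone imides with tert‑butyl bromoacetate, via (R)‑β‑methyl‑ and (S)‑β‑vinyl‑γ‑butyrolactone.

Assumption: the target is read as an octahydro‑2H‑cyclohepta[b]furan‑2‑one and its locants (C2 lactone carbonyl, C3, C3a, C4–C8, C8a) are used for the corresponding carbons of all intermediates; simple reagents are given with SMILES and carry no compound number.

## Fragment A (aldehyde 11)

Step 1
Reactants: 1 (4S)-4-benzyl-3-propanoyl-1,3-oxazolidin-2-one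
Product: 2 tert-butyl (3R)-4-[(4S)-4-benzyl-2-oxo-1,3-oxazolidin-3-yl]-3-methyl-4-oxobutanoate
Conditions: NaN(SiMe3)2, THF, −78 °C; BrCH2CO2t-Bu, −78 → −40 °C
Reagents that add atoms: tert-butyl bromoacetate, CC(C)(C)OC(=O)CBr
Why: Evans asymmetric alkylation, in which the chelated (Z)-sodium enolate is attacked by the bromoacetate on the face away from the benzyl group, setting the methyl-bearing centre (future C6).

Step 2
Reactants: 2 tert-butyl (3R)-4-[(4S)-4-benzyl-2-oxo-1,3-oxazolidin-3-yl]-3-methyl-4-oxobutanoate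
Product: 3 tert-butyl (3R)-4-hydroxy-3-methylbutanoate
Conditions: LiBH4, H2O (1 equiv), Et2O, 0 °C
Reagents that add atoms: none
Why: Reductive removal of the auxiliary, a chemoselective hydride reduction in which LiBH4 attacks the activated exocyclic imide carbonyl and spares the hindered tert-butyl ester, so the stereocentre is untouched.

Step 3
Reactants: 3 tert-butyl (3R)-4-hydroxy-3-methylbutanoate
Product: 4 (4R)-4-methyloxolan-2-one
Conditions: CF3CO2H, CH2Cl2, rt
Reagents that add atoms: none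
Why: Acid-mediated cleavage of the tert-butyl ester followed by spontaneous lactonisation of the γ-hydroxy acid, which does not involve the stereocentre.

Step 4
Reactants: 4 (4R)-4-methyloxolan-2-one
Product: 7 (3E,4R)-3-ethylidene-4-methyloxolan-2-one, via lithium aldolate 5 (not isolated), via mesylate 6 (not isolated)
Conditions: LiN(i-Pr)2, THF, −78 °C; CH3CHO; then MeSO2Cl, −78 → 0 °C; then DBU, rt
Reagents that add atoms: acetaldehyde, CC=O
Why: One-pot aldol condensation (aldol addition, O-mesylation, E1cB elimination), where the alkene geometry and the carbinol configuration of 5 are irrelevant because the next step passes through the planar dienolate.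

Step 5
Reactants: 7 (3E,4R)-3-ethylidene-4-methyloxolan-2-one
Product: 8 (3R,4S)-3-ethenyl-3-hydroxy-4-methyloxolan-2-one
Conditions: LiN(i-Pr)2, HMPA, THF, −78 °C; 3-phenyl-2-(phenylsulfonyl)oxaziridine, −78 °C; H2O
Reagents that add atoms: 3-phenyl-2-(phenylsulfonyl)oxaziridine, O=S(=O)(c1ccccc1)N1OC1c1ccccc1
Why: Davis oxidation of the extended lithium dienolate formed by γ-deprotonation, which is hydroxylated at the α-carbon anti to the neighbouring methyl group, creating the tertiary carbinol (future C7) with OH trans to methyl and unveiling the vinyl group by deconjugation.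

Step 6
Reactants: 8 (3R,4S)-3-ethenyl-3-hydroxy-4-methyloxolan-2-one
Product: 9 (3R,4S)-3-ethenyl-4-methyl-3-[(triethylsilyl)oxy]oxolan-2-one
Conditions: Et3SiOTf, 2,6-lutidine, CH2Cl2, 0 °C
Reagents that add atoms: triethylsilyl trifluoromethanesulfonate, CC[Si](CC)(CC)OS(=O)(=O)C(F)(F)F
Why: Silyl ether formation with a silyl triflate, reactive enough for a tertiary alcohol and giving a group that survives organolithium, oxidation and metathesis conditions.

Step 7
Reactants: 9 (3R,4S)-3-ethenyl-4-methyl-3-[(triethylsilyl)oxy]oxolan-2-one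
Product: 10 (2E,5R,6S)-5-ethenyl-7-hydroxy-6-methyl-5-[(triethylsilyl)oxy]hept-2-en-4-one
Conditions: (E)-1-bromoprop-1-ene, t-BuLi (2 equiv), Et2O, −78 °C; add 9 in THF, −78 °C; H2O quench at −78 °C
Reagents that add atoms: (E)-1-bromoprop-1-ene (used as (E)-prop-1-enyllithium), C/C=C/Br
Why: Mono-addition of an alkenyllithium to a lactone, whose tetrahedral lithium hemiketal is stable at −78 °C and collapses only on the cold quench, so the (E)-enone forms without over-addition, with retained alkene geometry and without base-induced silyl migration.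

Step 8
Reactants: 10 (2E,5R,6S)-5-ethenyl-7-hydroxy-6-methyl-5-[(triethylsilyl)oxy]hept-2-en-4-one
Product: 11 (2R,3R,5E)-3-ethenyl-2-methyl-4-oxo-3-[(triethylsilyl)oxy]hept-5-enal
Conditions: Dess–Martin periodinane, pyridine, CH2Cl2, 0 °C → rt
Reagents that add atoms: none
Why: Dess–Martin oxidation of the primary alcohol under buffered, non-basic conditions, which avoids epimerisation of the α-methyl aldehyde and β-elimination of the silyloxy group.

## Fragment B (iodide 20)

Step 9
Reactants: 12 (4S)-4-benzyl-1,3-oxazolidin-2-one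
Product: 13 (4S)-4-benzyl-3-[(2E)-but-2-enoyl]-1,3-oxazolidin-2-one
Conditions: n-BuLi, THF, −78 °C; (E)-but-2-enoyl chloride, −78 → 0 °C
Reagents that add atoms: (E)-but-2-enoyl chloride, C/C=C/C(=O)Cl
Why: N-acylation of the lithiated oxazolidinone with an acid chloride, a standard imide formation that leaves the auxiliary stereocentre untouched.

Step 10
Reactants: 13 (4S)-4-benzyl-3-[(2E)-but-2-enoyl]-1,3-oxazolidin-2-one
Product: 14 tert-butyl (3S)-3-[(4S)-4-benzyl-2-oxo-1,3-oxazolidine-3-carbonyl]pent-4-enoate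
Conditions: NaN(SiMe3)2, THF, −78 °C; BrCH2CO2t-Bu, −78 °C; AcOH quench
Reagents that add atoms: tert-butyl bromoacetate, CC(C)(C)OC(=O)CBr
Why: Evans alkylation of the chelated sodium dienolate (deconjugative α-alkylation), which reacts at the α-carbon on the face away from the benzyl group and so sets the vinyl-bearing centre (future C3a).

Step 11
Reactants: 14 tert-butyl (3S)-3-[(4S)-4-benzyl-2-oxo-1,3-oxazolidine-3-carbonyl]pent-4-enoate
Product: 15 tert-butyl (3S)-3-(hydroxymethyl)pent-4-enoate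
Conditions: LiBH4, H2O (1 equiv), Et2O, 0 °C
Reagents that add atoms: none
Why: Reductive removal of the auxiliary by chemoselective hydride reduction of the imide carbonyl, cold and weakly basic so that the allylic α-centre neither epimerises nor isomerises into conjugation.

Step 12
Reactants: 15 tert-butyl (3S)-3-(hydroxymethyl)pent-4-enoate
Product: 16 (4S)-4-ethenyloxolan-2-one
Conditions: CF3CO2H, CH2Cl2, rt
Reagents that add atoms: none
Why: Acid-mediated tert-butyl ester cleavage and lactonisation of the γ-hydroxy acid, which leaves the terminal alkene and the stereocentre alone.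

Step 13
Reactants: 16 (4S)-4-ethenyloxolan-2-one
Product: 17 (3R,4R)-4-ethenyl-3-methyloxolan-2-one
Conditions: LiN(i-Pr)2, THF, −78 °C; MeI, −78 → −40 °C
Reagents that add atoms: iodomethane, CI
Why: Lactone enolate alkylation in which iodomethane approaches the lithium enolate anti to the adjacent vinyl group, giving the 3,4-trans lactone and hence the future C3 configuration.

Step 14
Reactants: 17 (3R,4R)-4-ethenyl-3-methyloxolan-2-one
Product: 19 (2R,3R)-3-(iodomethyl)-2-methylpent-4-enoic acid, via trimethylsilyl ester 18 (not isolated)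
Conditions: Me3SiCl, NaI, MeCN, rt → 50 °C; then H2O
Reagents that add atoms: sodium iodide, [Na+].[I-]
Why: Lactone dealkylation with iodotrimethylsilane, in which carbonyl O-silylation and SN2 attack of iodide at the primary O–CH2 carbon open the ring without touching either stereocentre.

Step 15
Reactants: 19 (2R,3R)-3-(iodomethyl)-2-methylpent-4-enoic acid
Product: 20 tert-butyl (2R,3R)-3-(iodomethyl)-2-methylpent-4-enoate
Conditions: Cl3CC(=NH)Ot-Bu, BF3·OEt2 (cat.), CH2Cl2/cyclohexane, rt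
Reagents that add atoms: tert-butyl 2,2,2-trichloroacetimidate, CC(C)(C)OC(=N)C(Cl)(Cl)Cl
Why: Acid-catalysed tert-butyl esterification with a trichloroacetimidate, which avoids a free carboxylate that would displace the primary iodide and re-close the lactone.

## Union, ring closures and end game

Step 16
Reactants: 11 (2R,3R,5E)-3-ethenyl-2-methyl-4-oxo-3-[(triethylsilyl)oxy]hept-5-enal; 20 tert-butyl (2R,3R)-3-(iodomethyl)-2-methylpent-4-enoate
Product: 22 tert-butyl (2R,3R,5R,6S,7R,9E)-3,7-diethenyl-5-hydroxy-2,6-dimethyl-8-oxo-7-[(triethylsilyl)oxy]undec-9-enoate, via alkylchromium dichloride 21 (not isolated)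
Conditions: CrCl2 (4 equiv), cobalt phthalocyanine Co(C32H16N8) (cat.), DMF, rt; aqueous work-up
Reagents that add atoms: none
Why: Takai–Utimoto alkylchromium addition (cobalt-catalysed Nozaki–Hiyama-type coupling), in which the organochromium reagent adds only to the aldehyde and Felkin–Anh attack anti to the bulky quaternary C7 substituent gives the 5R alcohol (5,6-syn).

Step 17
Reactants: 22 tert-butyl (2R,3R,5R,6S,7R,9E)-3,7-diethenyl-5-hydroxy-2,6-dimethyl-8-oxo-7-[(triethylsilyl)oxy]undec-9-enoate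
Product: 23 tert-butyl (2R,3R,5R,6S,7R,9E)-5-[(tert-butyldimethylsilyl)oxy]-3,7-diethenyl-2,6-dimethyl-8-oxo-7-[(triethylsilyl)oxy]undec-9-enoate
Conditions: t-BuMe2SiOTf, 2,6-lutidine, CH2Cl2, −78 °C
Reagents that add atoms: tert-butyldimethylsilyl trifluoromethanesulfonate, CC(C)(C)[Si](C)(C)OS(=O)(=O)C(F)(F)F
Why: Silyl ether formation at low temperature, which is much faster than attack of the triflate on the tert-butyl ester or the enone and blocks the C5 hydroxyl against hemiketal formation and later acylation.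

Step 18
Reactants: 23 tert-butyl (2R,3R,5R,6S,7R,9E)-5-[(tert-butyldimethylsilyl)oxy]-3,7-diethenyl-2,6-dimethyl-8-oxo-7-[(triethylsilyl)oxy]undec-9-enoate
Product: 24 tert-butyl (2R)-2-[(1R,4R,5S,6R)-4-[(2E)-but-2-enoyl]-6-[(tert-butyldimethylsilyl)oxy]-5-methyl-4-[(triethylsilyl)oxy]cyclohept-2-en-1-yl]propanoate
Conditions: second-generation Grubbs catalyst RuCl2(=CHPh)(PCy3)(H2IMes) (5 mol %), CH2Cl2 (2 mM), 40 °C
Reagents that add atoms: none
Why: Ring-closing metathesis of the two terminal vinyl groups, which forms the seven-membered ring (C8=C8a, necessarily Z) with loss of ethene while the electron-poor disubstituted enone alkene stays out.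

Step 19
Reactants: 24 tert-butyl (2R)-2-[(1R,4R,5S,6R)-4-[(2E)-but-2-enoyl]-6-[(tert-butyldimethylsilyl)oxy]-5-methyl-4-[(triethylsilyl)oxy]cyclohept-2-en-1-yl]propanoate
Product: 26 (3R,3aS,5R,6S,7S,8S,8aR)-7-[(2E)-but-2-enoyl]-5-[(tert-butyldimethylsilyl)oxy]-8-hydroxy-3,6-dimethyl-7-[(triethylsilyl)oxy]octahydro-2H-cyclohepta[b]furan-2-one, via epoxide 25 (not isolated)
Conditions: mCPBA, CH2Cl2, 0 °C → rt; then camphorsulfonic acid (cat.), rt
Reagents that add atoms: 3-chloroperbenzoic acid, OOC(=O)c1cccc(Cl)c1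
Why: Prilezhaev epoxidation of the only electron-rich alkene on the face opposite the C7 silyloxy group and the C3a side chain, then acid-catalysed 5-exo opening of the oxirane at C8a by the ester carbonyl with inversion and loss of isobutene, giving the cis-fused lactone and the C8 hydroxyl trans to the lactone oxygen.

Step 20
Reactants: 26 (3R,3aS,5R,6S,7S,8S,8aR)-7-[(2E)-but-2-enoyl]-5-[(tert-butyldimethylsilyl)oxy]-8-hydroxy-3,6-dimethyl-7-[(triethylsilyl)oxy]octahydro-2H-cyclohepta[b]furan-2-one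
Product: 27 (3R,3aS,5R,6S,7S,8S,8aR)-7-[(2E)-but-2-enoyl]-5-[(tert-butyldimethylsilyl)oxy]-3,6-dimethyl-2-oxo-7-[(triethylsilyl)oxy]octahydro-2H-cyclohepta[b]furan-8-yl (2E)-2-methylbut-2-enoate
Conditions: (E)-2-methylbut-2-enoyl chloride, pyridine, DMAP, CH2Cl2, 0 → 40 °C
Reagents that add atoms: (E)-2-methylbut-2-enoyl chloride (tigloyl chloride), C/C=C(C)/C(=O)Cl
Why: DMAP-catalysed acylation (nucleophilic catalysis) of the only free hydroxyl, with pyridine rather than a trialkylamine to avoid vinylketene formation and with the thermodynamically preferred (E)-tiglate geometry retained.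

Step 21
Reactants: 27 (3R,3aS,5R,6S,7S,8S,8aR)-7-[(2E)-but-2-enoyl]-5-[(tert-butyldimethylsilyl)oxy]-3,6-dimethyl-2-oxo-7-[(triethylsilyl)oxy]octahydro-2H-cyclohepta[b]furan-8-yl (2E)-2-methylbut-2-enoate
Product: 28 (3R,3aS,5R,6S,7S,8S,8aR)-7-[(2E)-but-2-enoyl]-5,7-dihydroxy-3,6-dimethyl-2-oxooctahydro-2H-cyclohepta[b]furan-8-yl (2E)-2-methylbut-2-enoate
Conditions: HF·pyridine, THF, 0 °C → rt
Reagents that add atoms: none
Why: Fluoride-mediated desilylation of both silyl ethers under mildly acidic conditions that leave the enone, the tiglate and the lactone (including its epimerisable C3) untouched.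

## Compound list

1 | (4S)-4-benzyl-3-propanoyl-1,3-oxazolidin-2-one | CCC(=O)N1[C@@H](Cc2ccccc2)COC1=O | starting material
2 | tert-butyl (3R)-4-[(4S)-4-benzyl-2-oxo-1,3-oxazolidin-3-yl]-3-methyl-4-oxobutanoate | CC(C)(C)OC(=O)C[C@@H](C)C(=O)N1[C@@H](Cc2ccccc2)COC1=O | intermediate
3 | tert-butyl (3R)-4-hydroxy-3-methylbutanoate | CC(C)(C)OC(=O)C[C@@H](C)CO | intermediate
4 | (4R)-4-methyloxolan-2-one | C[C@H]1COC(=O)C1 | intermediate
5 | lithium 1-[(3S,4R)-4-methyl-2-oxooxolan-3-yl]ethan-1-olate (3,4-trans; epimer mixture at the carbinol carbon) | C[C@H]1COC(=O)[C@@H]1C(C)[O-].[Li+] | intermediate (not isolated)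
6 | 1-[(3S,4R)-4-methyl-2-oxooxolan-3-yl]ethyl methanesulfonate (epimer mixture at the sulfonate carbon) | C[C@H]1COC(=O)[C@@H]1C(C)OS(C)(=O)=O | intermediate (not isolated)
7 | (3E,4R)-3-ethylidene-4-methyloxolan-2-one | C/C=C1/C(=O)OC[C@@H]1C | intermediate
8 | (3R,4S)-3-ethenyl-3-hydroxy-4-methyloxolan-2-one (OH trans to methyl) | C=C[C@@]1(O)[C@@H](C)COC1=O | intermediate
9 | (3R,4S)-3-ethenyl-4-methyl-3-[(triethylsilyl)oxy]oxolan-2-one | C=C[C@@]1(O[Si](CC)(CC)CC)[C@@H](C)COC1=O | intermediate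
10 | (2E,5R,6S)-5-ethenyl-7-hydroxy-6-methyl-5-[(triethylsilyl)oxy]hept-2-en-4-one | C/C=C/C(=O)[C@@](O[Si](CC)(CC)CC)(C=C)[C@@H](C)CO | intermediate
11 | (2R,3R,5E)-3-ethenyl-2-methyl-4-oxo-3-[(triethylsilyl)oxy]hept-5-enal (fragment A) | C/C=C/C(=O)[C@@](O[Si](CC)(CC)CC)(C=C)[C@@H](C)C=O | intermediate
12 | (4S)-4-benzyl-1,3-oxazolidin-2-one | O=C1N[C@@H](Cc2ccccc2)CO1 | starting material
13 | (4S)-4-benzyl-3-[(2E)-but-2-enoyl]-1,3-oxazolidin-2-one | C/C=C/C(=O)N1[C@@H](Cc2ccccc2)COC1=O | intermediate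
14 | tert-butyl (3S)-3-[(4S)-4-benzyl-2-oxo-1,3-oxazolidine-3-carbonyl]pent-4-enoate | C=C[C@H](CC(=O)OC(C)(C)C)C(=O)N1[C@@H](Cc2ccccc2)COC1=O | intermediate
15 | tert-butyl (3S)-3-(hydroxymethyl)pent-4-enoate | C=C[C@H](CC(=O)OC(C)(C)C)CO | intermediate
16 | (4S)-4-ethenyloxolan-2-one | C=C[C@H]1COC(=O)C1 | intermediate
17 | (3R,4R)-4-ethenyl-3-methyloxolan-2-one (3,4-trans) | C=C[C@H]1COC(=O)[C@@H]1C | intermediate
18 | trimethylsilyl (2R,3R)-3-(iodomethyl)-2-methylpent-4-enoate | IC[C@H](C=C)[C@@H](C)C(=O)O[Si](C)(C)C | intermediate (not isolated)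
19 | (2R,3R)-3-(iodomethyl)-2-methylpent-4-enoic acid | IC[C@H](C=C)[C@@H](C)C(=O)O | intermediate
20 | tert-butyl (2R,3R)-3-(iodomethyl)-2-methylpent-4-enoate (fragment B) | IC[C@H](C=C)[C@@H](C)C(=O)OC(C)(C)C | intermediate
21 | dichloro[(2R,3R)-4-(tert-butoxy)-2-ethenyl-3-methyl-4-oxobutyl]chromium | Cl[Cr](Cl)C[C@H](C=C)[C@@H](C)C(=O)OC(C)(C)C | intermediate (not isolated)
22 | tert-butyl (2R,3R,5R,6S,7R,9E)-3,7-diethenyl-5-hydroxy-2,6-dimethyl-8-oxo-7-[(triethylsilyl)oxy]undec-9-enoate | C/C=C/C(=O)[C@@](O[Si](CC)(CC)CC)(C=C)[C@@H](C)[C@H](O)C[C@H](C=C)[C@@H](C)C(=O)OC(C)(C)C | intermediate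
23 | tert-butyl (2R,3R,5R,6S,7R,9E)-5-[(tert-butyldimethylsilyl)oxy]-3,7-diethenyl-2,6-dimethyl-8-oxo-7-[(triethylsilyl)oxy]undec-9-enoate | C/C=C/C(=O)[C@@](O[Si](CC)(CC)CC)(C=C)[C@@H](C)[C@H](O[Si](C)(C)C(C)(C)C)C[C@H](C=C)[C@@H](C)C(=O)OC(C)(C)C | intermediate
24 | tert-butyl (2R)-2-[(1R,4R,5S,6R)-4-[(2E)-but-2-enoyl]-6-[(tert-butyldimethylsilyl)oxy]-5-methyl-4-[(triethylsilyl)oxy]cyclohept-2-en-1-yl]propanoate | C/C=C/C(=O)[C@]1(O[Si](CC)(CC)CC)[C@@H](C)[C@H](O[Si](C)(C)C(C)(C)C)C[C@@H]([C@@H](C)C(=O)OC(C)(C)C)C=C1 | intermediate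
25 | 2,3-epoxide of cycloheptene 24, oxirane oxygen trans to the C4 triethylsilyloxy group and to the C1 side chain | C/C=C/C(=O)[C@]1(O[Si](CC)(CC)CC)[C@@H](C)[C@H](O[Si](C)(C)C(C)(C)C)C[C@@H]([C@@H](C)C(=O)OC(C)(C)C)[C@@H]2O[C@H]12 | intermediate (not isolated)
26 | (3R,3aS,5R,6S,7S,8S,8aR)-7-[(2E)-but-2-enoyl]-5-[(tert-butyldimethylsilyl)oxy]-8-hydroxy-3,6-dimethyl-7-[(triethylsilyl)oxy]octahydro-2H-cyclohepta[b]furan-2-one | C/C=C/C(=O)[C@]1(O[Si](CC)(CC)CC)[C@@H](C)[C@H](O[Si](C)(C)C(C)(C)C)C[C@@H]2[C@@H](OC(=O)[C@@H]2C)[C@@H]1O | intermediate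
27 | (3R,3aS,5R,6S,7S,8S,8aR)-7-[(2E)-but-2-enoyl]-5-[(tert-butyldimethylsilyl)oxy]-3,6-dimethyl-2-oxo-7-[(triethylsilyl)oxy]octahydro-2H-cyclohepta[b]furan-8-yl (2E)-2-methylbut-2-enoate | C/C=C/C(=O)[C@]1(O[Si](CC)(CC)CC)[C@@H](C)[C@H](O[Si](C)(C)C(C)(C)C)C[C@@H]2[C@@H](OC(=O)[C@@H]2C)[C@@H]1OC(=O)/C(C)=C/C | intermediate
28 | (3R,3aS,5R,6S,7S,8S,8aR)-7-[(2E)-but-2-enoyl]-5,7-dihydroxy-3,6-dimethyl-2-oxooctahydro-2H-cyclohepta[b]furan-8-yl (2E)-2-methylbut-2-enoate (CNP0183494.2) | C/C=C/C(=O)[C@]1(O)[C@@H](C)[C@H](O)C[C@@H]2[C@@H](OC(=O)[C@@H]2C)[C@@H]1OC(=O)/C(C)=C/C | target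

## Summary

Total step count: 21 (fragment A: steps 1–8; fragment B: steps 9–15; union and end game: steps 16–21).

Longest linear sequence: 14 steps (1 → 11 by steps 1–8, then steps 16–21); the branch from 12 is 13 steps.

## The three steps most likely to fail

Step 16 (fragment union). The aldehyde is α-branched and neopentyl-like, so the alkylchromium may add slowly. The primary radical on the way to 21 is a homoallyl radical that can undergo a 1,2-vinyl shift. The Felkin preference may be only moderate. Fallback, setting out from 20: zinc insertion (Zn dust, LiCl, THF) gives the alkylzinc iodide F1. Me3SiCH2Li converts this into the mixed diorganozinc F2, whose trimethylsilylmethyl group does not transfer. F2 is then added to aldehyde 11 with Ti(OiPr)4 and catalytic trans-N,N′-(cyclohexane-1,2-diyl)bis(trifluoromethanesulfonamide), using the ligand antipode that reinforces the Felkin sense. This polar, catalyst-controlled addition touches neither the enone nor the ester and comes back to the route at 22.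

Step 19 (epoxidation and lactonisation). The required face is chosen only by sterics (anti to the C7 silyloxy group and the C3a side chain), and the acid step could divert into a semipinacol shift of the α-silyloxy epoxide. Fallback, setting out from 22 with the silylation of step 17 left out: ring-closing metathesis of 22 with the same ruthenium catalyst gives the cycloheptenol F3. VO(acac)2 with t-BuOOH delivers the oxirane from the face of the free C5 hydroxyl, which is the required face, to give the epoxy alcohol F4. Catalytic camphorsulfonic acid closes the lactone to the dihydroxy lactone F5. t-BuMe2SiCl with imidazole silylates only the unhindered C5 hydroxyl of F5, which comes back to the route at 26.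

Step 20 (tigloylation). The C8 hydroxyl lies between the quaternary C7 carrying the triethylsilyloxy group and the ring-fusion carbon, so acylation with an α-branched, conjugated acid chloride may stall. Fallback, setting out from 26: brief treatment with pyridine-buffered HF·pyridine at 0 °C removes only the more labile triethylsilyl ether and gives the diol F6, in which the C8 hydroxyl is far less shielded and the tertiary C7 hydroxyl does not acylate. Tigloyl chloride with pyridine and DMAP then gives the tiglate F7, and HF·pyridine at room temperature removes the remaining silyl ether of F7, which comes back to the route at 28.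

## Further compounds

F1 | step 16 | iodo[(2R,3R)-4-(tert-butoxy)-2-ethenyl-3-methyl-4-oxobutyl]zinc | I[Zn]C[C@H](C=C)[C@@H](C)C(=O)OC(C)(C)C
F2 | step 16 | [(2R,3R)-4-(tert-butoxy)-2-ethenyl-3-methyl-4-oxobutyl][(trimethylsilyl)methyl]zinc | C[Si](C)(C)C[Zn]C[C@H](C=C)[C@@H](C)C(=O)OC(C)(C)C
F3 | step 19 | tert-butyl (2R)-2-[(1R,4R,5S,6R)-4-[(2E)-but-2-enoyl]-6-hydroxy-5-methyl-4-[(triethylsilyl)oxy]cyclohept-2-en-1-yl]propanoate | C/C=C/C(=O)[C@]1(O[Si](CC)(CC)CC)[C@@H](C)[C@H](O)C[C@@H]([C@@H](C)C(=O)OC(C)(C)C)C=C1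
F4 | step 19 | 2,3-epoxide of F3, oxirane oxygen cis to the C6 hydroxyl and trans to the C4 triethylsilyloxy group | C/C=C/C(=O)[C@]1(O[Si](CC)(CC)CC)[C@@H](C)[C@H](O)C[C@@H]([C@@H](C)C(=O)OC(C)(C)C)[C@@H]2O[C@H]12
F5 | step 19 | (3R,3aS,5R,6S,7S,8S,8aR)-7-[(2E)-but-2-enoyl]-5,8-dihydroxy-3,6-dimethyl-7-[(triethylsilyl)oxy]octahydro-2H-cyclohepta[b]furan-2-one | C/C=C/C(=O)[C@]1(O[Si](CC)(CC)CC)[C@@H](C)[C@H](O)C[C@@H]2[C@@H](OC(=O)[C@@H]2C)[C@@H]1O
F6 | step 20 | (3R,3aS,5R,6S,7S,8S,8aR)-7-[(2E)-but-2-enoyl]-5-[(tert-butyldimethylsilyl)oxy]-7,8-dihydroxy-3,6-dimethyloctahydro-2H-cyclohepta[b]furan-2-one | C/C=C/C(=O)[C@]1(O)[C@@H](C)[C@H](O[Si](C)(C)C(C)(C)C)C[C@@H]2[C@@H](OC(=O)[C@@H]2C)[C@@H]1O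
F7 | step 20 | (3R,3aS,5R,6S,7S,8S,8aR)-7-[(2E)-but-2-enoyl]-5-[(tert-butyldimethylsilyl)oxy]-7-hydroxy-3,6-dimethyl-2-oxooctahydro-2H-cyclohepta[b]furan-8-yl (2E)-2-methylbut-2-enoate | C/C=C/C(=O)[C@]1(O)[C@@H](C)[C@H](O[Si](C)(C)C(C)(C)C)C[C@@H]2[C@@H](OC(=O)[C@@H]2C)[C@@H]1OC(=O)/C(C)=C/C
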